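The cyclohexane ring is cut at the C3–C4 bond (quinic numbering, C1 bearing CO2H), because the C3 and C4 oxygens are cis to each other while O4 is trans to O5, the pattern a samarium-bridged pinacol coupling beside an α-alkoxy centre produces. One SmI2 reduction of a 1,6-dialdehyde (C3 and C4 as CHO) thus forms this bond, closes the carbocycle and sets both carbinol centres. In the precursor the C1 hydroxy acid remains masked as the pivalaldehyde dioxolanone inherited from (S)-malic acid, which fixes C1, and O5 is a benzyl ether on a centre set by reagent-controlled enone reduction. Afterwards O3 is silylated, O5 unmasked, and O4 and O5 are acylated before one acidic deprotection.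

Key step: step 7

Remark: ring positions follow quinic acid numbering (C1 quaternary, C3 free carbinol, C4 and C5 esterified), also for the open-chain intermediates; in the oxazaborolidine reduction the vinyl group is assumed to act as the larger ketone substituent, as is usual for enones.

Step 1
Reactants: 1 (S)-malic acid; 2 pivalaldehyde
Product: 3 2-[(2S,4S)-2-tert-butyl-5-oxo-1,3-dioxolan-4-yl]acetic acid (cis acetal)
Conditions: TsOH·H2O (cat.), H2SO4 (cat.), pentane, reflux, Dean–Stark trap; recrystallisation
Reagents that add atoms: none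
Why: Acid-catalysed acetalisation with azeotropic removal of water closes the five-membered dioxolanone on the α-hydroxy acid unit, and the cis acetal (tert-butyl and CH2CO2H on the same face, acetal carbon S) is the thermodynamic product induced by the malic acid centre and is purified by crystallisation.

Step 2
Reactants: 3 2-[(2S,4S)-2-tert-butyl-5-oxo-1,3-dioxolan-4-yl]acetic acid; 4 allyl bromide
Product: 5 2-[(2S,4S)-4-allyl-2-tert-butyl-5-oxo-1,3-dioxolan-4-yl]acetic acid (allyl trans to tert-butyl)
Conditions: LiN(SiMe3)2 (2.1 equiv), THF, −78 °C; then 4, −78 → −30 °C; 1 M HCl work-up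
Reagents that add atoms: none
Why: Two equivalents of base give the carboxylate/lactone-enolate dianion, which allyl bromide alkylates on the face opposite the tert-butyl group (enolate alkylation with self-regeneration of the stereocentre), so that allyl replaces the former α-hydrogen with retention and the quaternary C1 centre is set by the acetal carbon.

Step 3
Reactants: 5 2-[(2S,4S)-4-allyl-2-tert-butyl-5-oxo-1,3-dioxolan-4-yl]acetic acid; 6 vinylmagnesium bromide
Product: 9 (2S,5S)-5-allyl-2-tert-butyl-5-(2-oxobut-3-en-1-yl)-1,3-dioxolan-4-one, via acid chloride 7 (not isolated), via chloro(vinyl)zinc 8 (not isolated)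
Conditions: (COCl)2, DMF (cat.), CH2Cl2, 0 °C → rt, evaporate; separately 6 + ZnCl2, THF, 0 °C; combine with Pd(PPh3)4 (5 mol %), THF, 0 °C
Reagents that add atoms: none
Why: The acid chloride couples with the vinylzinc reagent under zerovalent palladium catalysis (Negishi acylation), a neutral ketone synthesis in which the organozinc leaves the acylal carbonyl alone and no base is present that could eliminate the β-oxygen at C1 from the new ketone; no stereocentre is involved.

Step 4
Reactants: 9 (2S,5S)-5-allyl-2-tert-butyl-5-(2-oxobut-3-en-1-yl)-1,3-dioxolan-4-one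
Product: 10 (2S,5S)-5-allyl-2-tert-butyl-5-[(2R)-2-hydroxybut-3-en-1-yl]-1,3-dioxolan-4-one
Conditions: (S)-2-methyl-CBS-oxazaborolidine [(S)-1-methyl-3,3-diphenyltetrahydro-1H,3H-pyrrolo[1,2-c][1,3,2]oxazaborole] (0.5 equiv), catecholborane (1.5 equiv), toluene, −78 °C; MeOH, then pH 7 buffer
Reagents that add atoms: none
Why: Corey–Bakshi–Shibata reduction, in which the (S)-oxazaborolidine binds the ketone oxygen at the lone pair beside the smaller CH2 substituent, with vinyl as the larger group, and delivers hydride from catecholborane to one carbonyl face to give the (R)-carbinol (future C5) under reagent control, while catecholborane at −78 °C should neither hydroborate the terminal alkenes nor reduce the acylal.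

Step 5
Reactants: 10 (2S,5S)-5-allyl-2-tert-butyl-5-[(2R)-2-hydroxybut-3-en-1-yl]-1,3-dioxolan-4-one
Product: 11 (2S,5S)-5-allyl-5-[(2R)-2-(benzyloxy)but-3-en-1-yl]-2-tert-butyl-1,3-dioxolan-4-one
Conditions: BnOC(=NH)CCl3 (1.5 equiv), TfOH (5 mol %), CH2Cl2–cyclohexane 1:2, 0 °C → rt
Reagents that add atoms: benzyl 2,2,2-trichloroacetimidate, N=C(OCc1ccccc1)C(Cl)(Cl)Cl
Why: Acid-catalysed benzylation with the trichloroacetimidate (O-alkylation via the protonated imidate) caps O5 without forming an alkoxide that could attack the C1 acylal carbonyl and lactonise, and it gives an ether that cannot migrate to O4 later and is removable by hydrogenolysis independently of silyl ethers.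

Step 6
Reactants: 11 (2S,5S)-5-allyl-5-[(2R)-2-(benzyloxy)but-3-en-1-yl]-2-tert-butyl-1,3-dioxolan-4-one
Product: 12 (2R)-2-(benzyloxy)-3-[(2S,4R)-2-tert-butyl-5-oxo-4-(2-oxoethyl)-1,3-dioxolan-4-yl]propanal (geometry as in 11; the 2-oxoethyl arm trans to tert-butyl)
Conditions: O3, CH2Cl2, −78 °C; then Me2S, −78 °C → rt; used crude
Reagents that add atoms: ozone, [O-][O+]=O
Why: Ozonolysis with reductive work-up cleaves both terminal alkenes to the C3 and C4 aldehydes at −78 °C under neutral conditions, which spare the benzyl ether, the acylal and the epimerisable C5 centre, and the crude dialdehyde is used at once to avoid elimination of the β-oxygen at C1.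

Step 7
Reactants: 12 (2R)-2-(benzyloxy)-3-[(2S,4R)-2-tert-butyl-5-oxo-4-(2-oxoethyl)-1,3-dioxolan-4-yl]propanal
Product: 13 5-O-benzylquinic acid masked at C1 as the spiro pivalaldehyde acetal (2-tert-butyl-1,3-dioxolan-4-one, acetal carbon S, tert-butyl on the C6 side), with a free cis-3,4-diol on the face of O1 and 5-OBn on the opposite face
Conditions: SmI2 (3 equiv, 0.1 M in THF), t-BuOH (3 equiv), THF, slow addition of 12 at high dilution, −78 → −30 °C; sat. aq. NH4Cl
Reagents that add atoms: none
Why: SmI2 transfers one electron to an aldehyde (most likely the chelating α-benzyloxy aldehyde at C4), the samarium ketyl adds through carbon to the C3 carbonyl carbon, and a second equivalent of SmI2 reduces the resulting alkoxy radical to a samarium diolate that tert-butanol and the work-up protonate. The closest known reaction type is the SmI2 pinacol cyclisation of alkoxy-substituted 1,6-dialdehydes made from sugars to cis-cyclohexane-1,2-diols. The cyclohexane ring C1–C6 closes by a 6-exo-trig ketyl addition to C=O that forms the C3–C4 bond. Both new oxygens are held on one trivalent samarium centre in the transition state, which makes the 3,4-diol cis, and this diol forms anti to the C5 benzyloxy group because the chair-like transition state keeps C5–OBn pseudo-equatorial and turns the ketyl C–O dipole away from it, so O4 ends trans to O5 and O3 cis to O4, while C1 is remote and already fixed. The step needs chemoselectivity for the two aldehydes over the acylal carbonyl, secured by −78 °C and the absence of HMPA, and ring closure in preference to intermolecular coupling or β-loss of benzyloxide, secured by slow addition at high dilution with a proton source present.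

Step 8
Reactants: 13 5-O-benzylquinic acid C1 spiro pivalaldehyde acetal
Product: 14 5-O-benzyl-3-O-(tert-butyldimethylsilyl)quinic acid C1 spiro pivalaldehyde acetal (4-OH free)
Conditions: TBSCl (1.1 equiv), imidazole (2.5 equiv), DMF, 0 °C
Reagents that add atoms: tert-butyldimethylsilyl chloride, CC(C)(C)[Si](C)(C)Cl
Why: Silyl ether formation under kinetic control should favour O3, which has a single oxygenated neighbour, over O4, which is flanked by O3 and the benzylated O5, the same preference that leaves the central hydroxyl of cyclohexane-1,2,3-triols such as methyl quinate free when the outer ones are silylated.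

Step 9
Reactants: 14 5-O-benzyl-3-O-(tert-butyldimethylsilyl)quinic acid C1 spiro pivalaldehyde acetal
Product: 15 3-O-(tert-butyldimethylsilyl)quinic acid C1 spiro pivalaldehyde acetal (4-OH and 5-OH free)
Conditions: H2 (1 atm), Pd/C (10 %), EtOAc, rt; used directly
Reagents that add atoms: none
Why: Catalytic hydrogenolysis cleaves the benzyl ether under neutral conditions at a stage where no alkene is present, and the silyl ether and the acylal are inert to H2 and Pd/C in ethyl acetate.

Step 10
Reactants: 16 p-coumaric acid
Product: 17 (E)-4-acetoxycinnamic acid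
Conditions: Ac2O, pyridine, DMAP (cat.), rt; then H2O, dilute HCl
Reagents that add atoms: acetic anhydride, CC(=O)OC(C)=O
Why: Acetylation of the phenol (nucleophilic acyl substitution) masks the only group that would compete in the later acylation, and any mixed anhydride at the carboxyl group is hydrolysed back on aqueous work-up.

Step 11
Reactants: 17 (E)-4-acetoxycinnamic acid
Product: 18 (E)-4-acetoxycinnamoyl chloride
Conditions: (COCl)2, DMF (cat.), CH2Cl2, 0 °C → rt; evaporate
Reagents that add atoms: oxalyl chloride, O=C(Cl)C(=O)Cl
Why: Oxalyl chloride with catalytic DMF converts the acid to the acid chloride through the Vilsmeier-type chloroiminium species without touching the aryl acetate or the E-alkene.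

Step 12
Reactants: 15 3-O-(tert-butyldimethylsilyl)quinic acid C1 spiro pivalaldehyde acetal; 18 (E)-4-acetoxycinnamoyl chloride
Product: 19 4,5-bis-O-[(E)-4-acetoxycinnamoyl]-3-O-(tert-butyldimethylsilyl)quinic acid C1 spiro pivalaldehyde acetal
Conditions: 18 (3 equiv), DMAP (0.5 equiv), pyridine, CH2Cl2, 0 °C → rt
Reagents that add atoms: none
Why: DMAP-catalysed acylation (nucleophilic catalysis via the acylpyridinium ion) esterifies both free secondary hydroxyls, excess acid chloride driving the hindered O4 to completion, while O1, O3 and the carboxyl group are all masked so that no other site can react.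

Step 13
Reactants: 19 4,5-bis-O-[(E)-4-acetoxycinnamoyl]-3-O-(tert-butyldimethylsilyl)quinic acid C1 spiro pivalaldehyde acetal
Product: 20 target
Conditions: 2 M aq. HCl–THF 1:3, rt, mild warming if needed
Reagents that add atoms: none
Why: Aqueous acid hydrolysis cleaves the acylal (a 1-alkoxyalkyl ester), the silyl ether and the two aryl acetates in one operation, whereas the conjugated cinnamate esters of secondary alcohols hydrolyse much more slowly and base-promoted acyl migration around the ring is suppressed at low pH.

Compound list
1 | (S)-malic acid | OC(=O)C[C@H](O)C(=O)O | starting material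
2 | pivalaldehyde (2,2-dimethylpropanal) | CC(C)(C)C=O | starting material
3 | 2-[(2S,4S)-2-tert-butyl-5-oxo-1,3-dioxolan-4-yl]acetic acid (cis acetal) | OC(=O)C[C@@H]1O[C@H](C(C)(C)C)OC1=O | intermediate
4 | allyl bromide | C=CCBr | starting material
5 | 2-[(2S,4S)-4-allyl-2-tert-butyl-5-oxo-1,3-dioxolan-4-yl]acetic acid (allyl trans to tert-butyl) | OC(=O)C[C@]1(CC=C)O[C@H](C(C)(C)C)OC1=O | intermediate
6 | vinylmagnesium bromide | C=C[Mg]Br | starting material
7 | 2-[(2S,4S)-4-allyl-2-tert-butyl-5-oxo-1,3-dioxolan-4-yl]acetyl chloride | ClC(=O)C[C@]1(CC=C)O[C@H](C(C)(C)C)OC1=O | intermediate (not isolated)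
8 | chloro(vinyl)zinc | C=C[Zn]Cl | intermediate (not isolated)
9 | (2S,5S)-5-allyl-2-tert-butyl-5-(2-oxobut-3-en-1-yl)-1,3-dioxolan-4-one | C=CC(=O)C[C@]1(CC=C)O[C@H](C(C)(C)C)OC1=O | intermediate
10 | (2S,5S)-5-allyl-2-tert-butyl-5-[(2R)-2-hydroxybut-3-en-1-yl]-1,3-dioxolan-4-one | C=C[C@H](O)C[C@]1(CC=C)O[C@H](C(C)(C)C)OC1=O | intermediate
11 | (2S,5S)-5-allyl-5-[(2R)-2-(benzyloxy)but-3-en-1-yl]-2-tert-butyl-1,3-dioxolan-4-one | C=C[C@H](OCc1ccccc1)C[C@]2(CC=C)O[C@H](C(C)(C)C)OC2=O | intermediate
12 | (2R)-2-(benzyloxy)-3-[(2S,4R)-2-tert-butyl-5-oxo-4-(2-oxoethyl)-1,3-dioxolan-4-yl]propanal (2-oxoethyl arm trans to tert-butyl) | O=C[C@H](OCc1ccccc1)C[C@]2(CC=O)O[C@H](C(C)(C)C)OC2=O | intermediate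
13 | 5-O-benzylquinic acid C1 spiro pivalaldehyde acetal (2-tert-butyl-1,3-dioxolan-4-one at C1, acetal carbon S; cis-3,4-diol, O4 trans to O5; natural quinic configuration) | O[C@@H]1[C@H](O)C[C@]2(O[C@H](C(C)(C)C)OC2=O)C[C@H]1OCc3ccccc3 | intermediate
14 | 5-O-benzyl-3-O-(tert-butyldimethylsilyl)quinic acid C1 spiro pivalaldehyde acetal | O[C@@H]1[C@H](O[Si](C)(C)C(C)(C)C)C[C@]2(O[C@H](C(C)(C)C)OC2=O)C[C@H]1OCc3ccccc3 | intermediate
15 | 3-O-(tert-butyldimethylsilyl)quinic acid C1 spiro pivalaldehyde acetal | O[C@@H]1[C@H](O[Si](C)(C)C(C)(C)C)C[C@]2(O[C@H](C(C)(C)C)OC2=O)C[C@H]1O | intermediate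
16 | p-coumaric acid | OC(=O)/C=C/c1ccc(O)cc1 | starting material
17 | (E)-4-acetoxycinnamic acid | CC(=O)Oc1ccc(/C=C/C(=O)O)cc1 | intermediate
18 | (E)-4-acetoxycinnamoyl chloride | CC(=O)Oc1ccc(/C=C/C(=O)Cl)cc1 | intermediate
19 | 4,5-bis-O-[(E)-4-acetoxycinnamoyl]-3-O-(tert-butyldimethylsilyl)quinic acid C1 spiro pivalaldehyde acetal | O=C(/C=C/c1ccc(OC(C)=O)cc1)O[C@@H]1[C@H](O[Si](C)(C)C(C)(C)C)C[C@]2(O[C@H](C(C)(C)C)OC2=O)C[C@H]1OC(=O)/C=C/c3ccc(OC(C)=O)cc3 | intermediate
20 | target | O=C(/C=C/c1ccc(O)cc1)O[C@@H]1[C@H](O)C[C@@](O)(C(=O)O)C[C@H]1OC(=O)/C=C/c1ccc(O)cc1 | target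

Total step count: 13. Longest linear sequence: 11 steps (steps 1–9, 12 and 13).

Steps most likely to fail

Step 7 (SmI2 pinacol closure). The ketyl may be reduced further and expel benzyloxide, or be protonated to the alcohol before the ring closes. Ring closure may also occur with poor facial selectivity, giving the trans-diol or the cis-diol on the O5 face. The fallback sets out from diene 11 and makes the same C3–C4 connection as an alkene. Ring-closing metathesis with second-generation Grubbs catalyst RuCl2(=CHPh)(H2IMes)(PCy3) in CH2Cl2 at 40 °C should give the spiro cyclohexene F1 with loss of ethylene. Dihydroxylation of F1 with catalytic OsO4 and N-methylmorpholine N-oxide in acetone–water should occur on the ring face opposite the allylic C5 benzyloxy group and give the cis-3,4-diol 13, where the route is rejoined.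

Step 4 (oxazaborolidine reduction). The catalyst may discriminate poorly between the vinyl group and the CH2 arm leading to the quaternary carbon, so that hydride reaches both carbonyl faces and the C5 epimers form together. The fallback sets out from acid chloride 7 (made from 5 as in step 3) and replaces the enone by an ynone, for which reagent control is more dependable. Sonogashira-type acylation of trimethylsilylacetylene with 7 (PdCl2(PPh3)2, CuI, Et3N, THF, 0 °C) should give the silyl ynone F2. Noyori asymmetric transfer hydrogenation with RuCl[(R,R)-TsDPEN](p-cymene) in 2-propanol should give the (R)-propargylic alcohol F3. Bu4NF buffered with AcOH removes the silyl group to give the terminal alkyne F4. Semi-hydrogenation over Pd/CaCO3 poisoned with Pb(OAc)2 and quinoline then gives allylic alcohol 10, where the route is rejoined.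

Step 8 (silylation of O3). Silylation may occur at O4 or at both hydroxyls, because the two secondary alcohols differ only in their neighbours, and a silyl group on O4 would block an acylation site. The fallback sets out from diol 13 and uses tin-directed regiocontrol, which addresses the equatorial O4 of the cis-diol. Bu2SnO in toluene with azeotropic removal of water gives the 3,4-O-dibutylstannylene acetal F5. Benzyl bromide with Bu4NI then alkylates O4 to give the 4,5-di-O-benzyl ether F6 after KF work-up. The remaining O3–H is silylated with TBSOTf and 2,6-lutidine to give F7. Hydrogenolysis over Pd/C in EtOAc removes both benzyl groups at once and gives diol 15, where the route is rejoined.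

Further compounds
F1 | step 7 | 7-(benzyloxy)-2-tert-butyl-1,3-dioxaspiro[4.5]dec-8-en-4-one (C3=C4 cyclohexene, configuration at C1, C5 and the acetal carbon as in 11) | C1=C[C@H](OCc3ccccc3)C[C@]2(C1)O[C@H](C(C)(C)C)OC2=O
F2 | step 4 | (2S,5S)-5-allyl-2-tert-butyl-5-[2-oxo-4-(trimethylsilyl)but-3-yn-1-yl]-1,3-dioxolan-4-one | C[Si](C)(C)C#CC(=O)C[C@]1(CC=C)O[C@H](C(C)(C)C)OC1=O
F3 | step 4 | (2S,5S)-5-allyl-2-tert-butyl-5-[(2R)-2-hydroxy-4-(trimethylsilyl)but-3-yn-1-yl]-1,3-dioxolan-4-one | C[Si](C)(C)C#C[C@H](O)C[C@]1(CC=C)O[C@H](C(C)(C)C)OC1=O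
F4 | step 4 | (2S,5S)-5-allyl-2-tert-butyl-5-[(2R)-2-hydroxybut-3-yn-1-yl]-1,3-dioxolan-4-one | C#C[C@H](O)C[C@]1(CC=C)O[C@H](C(C)(C)C)OC1=O
F5 | step 8 | 3,4-O-dibutylstannylene acetal of 13 | CCCC[Sn]5(CCCC)O[C@@H]1[C@H](O5)C[C@]2(O[C@H](C(C)(C)C)OC2=O)C[C@H]1OCc3ccccc3
F6 | step 8 | 4,5-di-O-benzylquinic acid C1 spiro pivalaldehyde acetal (3-OH free) | C(c4ccccc4)O[C@@H]1[C@H](O)C[C@]2(O[C@H](C(C)(C)C)OC2=O)C[C@H]1OCc3ccccc3
F7 | step 8 | 4,5-di-O-benzyl-3-O-(tert-butyldimethylsilyl)quinic acid C1 spiro pivalaldehyde acetal | C(c4ccccc4)O[C@@H]1[C@H](O[Si](C)(C)C(C)(C)C)C[C@]2(O[C@H](C(C)(C)C)OC2=O)C[C@H]1OCc3ccccc3
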